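**Plan**

1. Retrosynthetic cuts, in order: (a) the three benzyl esters and the chain double bond (hydrogenation), then the chain between carbons 2 and 3 counted from the side-chain CH (cross-metathesis); (b) the oxolane C2–C3 bond, quaternary carbon to ring CH2; (c) the allyl–CH bond.
2. Enabling feature: in the 5-oxooxolane-2-carboxylic acid ring, O1 and the C2 carboxyl are an α-hydroxy acid, and carbonyl carbon C5 lies 1,3 to C2 across O1. At the aldehyde level C5 can therefore be the acetal carbon of a 1,3-dioxolan-4-one that holds its C4–C3 arm (as CH2CH2Br) over the enolizable C2.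
3. Forward: anti-allylation of diethyl (S)-malate, saponification, cis-dioxolanone from 3-bromopropanal dimethyl acetal, then bridging enolate alkylation. This closes the oxolane ring inside a 2,7-dioxabicyclo[2.2.1]heptan-3-one.
4. Acylal hydrolysis and lactol oxidation give the γ-lactone diacid; benzylation, cross-metathesis with the non-8-enyl ester of (R)-malic acid 4-benzyl ester and one hydrogenation finish the synthesis.
5. Stereochemistry: the side-chain CH comes from (S)-malate by Frater–Seebach alkylation. The quaternary carbon is set by relay (malate C2 → cis acetal carbon → back to C2, the new bond forming on the face of the tether). The (R)-malate unit comes from D-aspartic acid 4-benzyl ester by retentive diazotization.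

Key step: step 4

Assumption: the cross-metathesis product 16 is drawn as the E isomer; an E/Z mixture is expected and does not matter because the double bond is hydrogenated in step 10. Lactol 9 is an anomeric mixture.

**Route**

Step 1
Reactants: 1 diethyl (2S)-2-hydroxybutanedioate (diethyl L-malate); 2 allyl bromide
Product: 3 diethyl (2S,3R)-2-hydroxy-3-(prop-2-en-1-yl)butanedioate
Conditions: LiN(iPr)2 (2.1 equiv), THF, -78 to -20 °C; then 2, -78 to -10 °C; AcOH quench
Reagents that add atoms: none
Why: Frater–Seebach alkylation, in which the chelated lithium alkoxide–ester enolate dianion is allylated on the face anti to the carbinol oxygen substituent, so the 2,3-anti (2S,3R) diester should be the main product and the minor syn isomer is removed by chromatography.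

Step 2
Reactants: 3 diethyl (2S,3R)-2-hydroxy-3-(prop-2-en-1-yl)butanedioate
Product: 4 (2S,3R)-2-hydroxy-3-(prop-2-en-1-yl)butanedioic acid
Conditions: LiOH (4 equiv), THF/H2O, 0 °C to rt; then aq. HCl to pH 1, EtOAc extraction
Reagents that add atoms: lithium hydroxide, [Li+].[OH-]
Why: Ester saponification, in which the carboxylates formed resist enolization, so neither stereocenter should epimerize.

Step 3
Reactants: 4 (2S,3R)-2-hydroxy-3-(prop-2-en-1-yl)butanedioic acid; 5 3-bromo-1,1-dimethoxypropane
Product: 6 (2R)-2-[(2S,4S)-2-(2-bromoethyl)-5-oxo-1,3-dioxolan-4-yl]pent-4-enoic acid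
Conditions: 5 (1.3 equiv), TsOH·H2O (cat.), 1,2-dichloroethane, 60 °C, 5 Å molecular sieves; chromatography
Reagents that add atoms: none
Why: Acid-catalysed transacetalization under equilibrium control, in which the α-hydroxy acid should close the five-membered dioxolanone in preference to the six-membered dioxanone through the other carboxyl and the 2,4-cis isomer (both substituents pseudo-equatorial) should predominate, so the acetal carbon is set by relay from the malate carbinol carbon; the trans isomer is separated and re-equilibrated.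

Step 4
Reactants: 6 (2R)-2-[(2S,4S)-2-(2-bromoethyl)-5-oxo-1,3-dioxolan-4-yl]pent-4-enoic acid
Product: 8 (2R)-2-[(1S,4R)-3-oxo-2,7-dioxabicyclo[2.2.1]heptan-4-yl]pent-4-enoic acid, via dilithium carboxylate-enolate 7 (not isolated)
Conditions: LiN(SiMe3)2 (2.2 equiv), THF (0.02 M), -78 to -20 °C; cold aq. HCl to pH 3
Reagents that add atoms: none
Why: Proposed new method: LiN(SiMe3)2 first forms the lithium carboxylate, which shuts off enolization at the side-chain CH, then removes the dioxolanone C4–H, and the enolate carbon displaces the primary bromide held over it by the two-carbon arm of the acetal carbon. The closest known reaction types are the intermolecular alkylation of 1,3-dioxolan-4-one enolates (self-regeneration of stereocenters) and the intramolecular alkylation of 3-(2-haloethyl)cyclopentanone enolates to bicyclo[2.2.1]heptan-2-ones; new here is the acetal carbon serving as a tether that later becomes a ring carbon. The oxolane ring closes in a 5-(enolexo)-exo-tet mode and the second ring through the lactone carbonyl in a 6-(enolendo)-exo-tet mode, both allowed. The new quaternary stereocenter is controlled only by the acetal carbon, because the arm can reach only the enolate face on which it stands (a trans-bridged bicyclo[2.2.1] system cannot form); since the arm is cis to the side chain in 6, the new C–C bond takes the place of the side chain, the side chain takes the place of the former hydrogen, and the carbon becomes R. The step needs C-alkylation at the ring carbon in preference to deprotonation of the side-chain CH, loss of HBr or intermolecular reaction; the carboxylate, the non-nucleophilic amide base and high dilution are meant to secure this.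

Step 5
Reactants: 8 (2R)-2-[(1S,4R)-3-oxo-2,7-dioxabicyclo[2.2.1]heptan-4-yl]pent-4-enoic acid
Product: 10 (2R)-2-[(1R)-1-carboxybut-3-en-1-yl]-5-oxooxolane-2-carboxylic acid, via lactol diacid 9 (not isolated)
Conditions: TFA (cat.), MeCN/H2O, rt; then TEMPO (cat.), PhI(OAc)2, same flask, rt
Reagents that add atoms: water, O
Why: Acid hydrolysis of the strained bicyclic acylal releases the C2 carboxyl and the lactol, which the oxoammonium salt from TEMPO/PhI(OAc)2 should oxidize to the γ-lactone without touching the terminal alkene or either stereocenter.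

Step 6
Reactants: 10 (2R)-2-[(1R)-1-carboxybut-3-en-1-yl]-5-oxooxolane-2-carboxylic acid
Product: 11 benzyl (2R)-2-[(2R)-1-(benzyloxy)-1-oxopent-4-en-2-yl]-5-oxooxolane-2-carboxylate
Conditions: BnBr (2.4 equiv), KHCO3 (3 equiv), DMF, rt
Reagents that add atoms: benzyl bromide, BrCc1ccccc1
Why: SN2 O-alkylation of both carboxylates under weakly basic conditions, which should leave the lactone closed and the CH stereocenter unenolized.

Step 7
Reactants: 12 (2R)-2-amino-4-(benzyloxy)-4-oxobutanoic acid (D-aspartic acid 4-benzyl ester)
Product: 13 (2R)-4-(benzyloxy)-2-hydroxy-4-oxobutanoic acid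
Conditions: NaNO2, 1 M aq. H2SO4, 0 °C to rt
Reagents that add atoms: water, O
Why: Diazotization of an α-amino acid, in which the neighbouring carboxylate displaces N2 to an α-lactone that water reopens, so the hydroxyl should arrive with net retention (double inversion) and the benzyl ester survives cold dilute acid.

Step 8
Reactants: 13 (2R)-4-(benzyloxy)-2-hydroxy-4-oxobutanoic acid; 14 9-bromonon-1-ene
Product: 15 4-benzyl 1-(non-8-en-1-yl) (2R)-2-hydroxybutanedioate
Conditions: KHCO3 (1.1 equiv), Bu4NI (cat.), DMF, 45 °C
Reagents that add atoms: none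
Why: SN2 alkylation of the only carboxylate by the primary bromide, which places the chain on the carboxyl next to the carbinol without protecting the hydroxyl, since bicarbonate does not ionize it.

Step 9
Reactants: 11 benzyl (2R)-2-[(2R)-1-(benzyloxy)-1-oxopent-4-en-2-yl]-5-oxooxolane-2-carboxylate; 15 4-benzyl 1-(non-8-en-1-yl) (2R)-2-hydroxybutanedioate
Product: 16 benzyl (2R)-2-[(2R,4E)-1-(benzyloxy)-12-{[(2R)-4-(benzyloxy)-2-hydroxy-4-oxobutanoyl]oxy}-1-oxododec-4-en-2-yl]-5-oxooxolane-2-carboxylate
Conditions: 15 (3 equiv), second-generation Hoveyda–Grubbs catalyst RuCl2(H2IMes)(=CH-C6H4-2-OiPr) (5 mol %), CH2Cl2, 40 °C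
Reagents that add atoms: none
Why: Olefin cross-metathesis of two terminal monosubstituted alkenes driven by loss of ethylene, with the cheaper partner in excess to favour the cross product.

Step 10
Reactants: 16 benzyl (2R)-2-[(2R,4E)-1-(benzyloxy)-12-{[(2R)-4-(benzyloxy)-2-hydroxy-4-oxobutanoyl]oxy}-1-oxododec-4-en-2-yl]-5-oxooxolane-2-carboxylate
Product: 17 (2R)-2-[(1R)-1-carboxy-11-{[(2R)-3-carboxy-2-hydroxypropanoyl]oxy}undecyl]-5-oxooxolane-2-carboxylic acid
Conditions: H2 (1 atm), palladium on carbon (Pd/C, 10 wt %), EtOAc/MeOH, rt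
Reagents that add atoms: none
Why: Heterogeneous hydrogenation saturates the chain alkene and hydrogenolyses the three benzyl esters under neutral conditions that should leave the alkyl ester, the lactone and all three stereocenters untouched.

**Compound list**

1 | diethyl (2S)-2-hydroxybutanedioate | CCOC(=O)C[C@H](O)C(=O)OCC | starting material
2 | allyl bromide | C=CCBr | starting material
3 | diethyl (2S,3R)-2-hydroxy-3-(prop-2-en-1-yl)butanedioate | C=CC[C@@H](C(=O)OCC)[C@H](O)C(=O)OCC | intermediate
4 | (2S,3R)-2-hydroxy-3-(prop-2-en-1-yl)butanedioic acid | C=CC[C@@H](C(=O)O)[C@H](O)C(=O)O | intermediate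
5 | 3-bromo-1,1-dimethoxypropane | COC(CCBr)OC | starting material
6 | (2R)-2-[(2S,4S)-2-(2-bromoethyl)-5-oxo-1,3-dioxolan-4-yl]pent-4-enoic acid | C=CC[C@@H](C(=O)O)[C@@H]1O[C@H](CCBr)OC1=O | intermediate
7 | dilithium carboxylate-enolate of 6 | C=CC[C@@H](C(=O)[O-])C1=C([O-])O[C@@H](CCBr)O1.[Li+].[Li+] | intermediate (not isolated)
8 | (2R)-2-[(1S,4R)-3-oxo-2,7-dioxabicyclo[2.2.1]heptan-4-yl]pent-4-enoic acid | C=CC[C@@H](C(=O)O)[C@@]12CC[C@@H](O1)OC2=O | intermediate
9 | (2R)-2-[(1R)-1-carboxybut-3-en-1-yl]-5-hydroxyoxolane-2-carboxylic acid (anomeric mixture) | C=CC[C@@H](C(=O)O)[C@@]1(C(=O)O)CCC(O)O1 | intermediate (not isolated)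
10 | (2R)-2-[(1R)-1-carboxybut-3-en-1-yl]-5-oxooxolane-2-carboxylic acid | C=CC[C@@H](C(=O)O)[C@@]1(C(=O)O)CCC(=O)O1 | intermediate
11 | benzyl (2R)-2-[(2R)-1-(benzyloxy)-1-oxopent-4-en-2-yl]-5-oxooxolane-2-carboxylate | C=CC[C@@H](C(=O)OCc1ccccc1)[C@@]1(C(=O)OCc2ccccc2)CCC(=O)O1 | intermediate
12 | (2R)-2-amino-4-(benzyloxy)-4-oxobutanoic acid | N[C@H](CC(=O)OCc1ccccc1)C(=O)O | starting material
13 | (2R)-4-(benzyloxy)-2-hydroxy-4-oxobutanoic acid | O=C(OCc1ccccc1)C[C@@H](O)C(=O)O | intermediate
14 | 9-bromonon-1-ene | C=CCCCCCCCBr | starting material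
15 | 4-benzyl 1-(non-8-en-1-yl) (2R)-2-hydroxybutanedioate | O=C(OCc1ccccc1)C[C@@H](O)C(=O)OCCCCCCCC=C | intermediate
16 | benzyl (2R)-2-[(2R,4E)-1-(benzyloxy)-12-{[(2R)-4-(benzyloxy)-2-hydroxy-4-oxobutanoyl]oxy}-1-oxododec-4-en-2-yl]-5-oxooxolane-2-carboxylate | O=C(OCc1ccccc1)C[C@@H](O)C(=O)OCCCCCCC/C=C/C[C@@H](C(=O)OCc1ccccc1)[C@@]1(C(=O)OCc2ccccc2)CCC(=O)O1 | intermediate
17 | (2R)-2-[(1R)-1-carboxy-11-{[(2R)-3-carboxy-2-hydroxypropanoyl]oxy}undecyl]-5-oxooxolane-2-carboxylic acid | O=C(O)C[C@@H](O)C(=O)OCCCCCCCCCC[C@@H](C(=O)O)[C@@]1(C(=O)O)CCC(=O)O1 | target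

**Count**

Total steps: 10. Longest linear sequence: 8 (steps 1–6, 9, 10); steps 7–8 make the malate fragment.

**Steps most likely to fail**

Step 4. The strained bridging alkylation may be slower than self-condensation of the enolate with a second dioxolanone carbonyl, loss of HBr from the bromoethyl arm, or proton exchange to the side-chain CH. The fallback uses established intermolecular self-regeneration of stereocenters; it sets out from 3 and comes back at 10. Mitsunobu inversion of the carbinol of 3 (4-nitrobenzoic acid, PPh3, diisopropyl azodicarboxylate) should give diethyl (2R,3R)-2-[(4-nitrobenzoyl)oxy]-3-(prop-2-en-1-yl)butanedioate F1. Saponification with LiOH should give (2R,3R)-2-hydroxy-3-(prop-2-en-1-yl)butanedioic acid F2. Acid-catalysed condensation with pivalaldehyde should give the cis acetal (2R)-2-[(2R,4R)-2-tert-butyl-5-oxo-1,3-dioxolan-4-yl]pent-4-enoic acid F3. Its dianion (LiN(SiMe3)2, 2 equiv, THF, -78 °C) should add to methyl acrylate on the face opposite the tert-butyl group, replacing the hydrogen with retention, to give (2R)-2-[(2R,4R)-2-tert-butyl-4-(3-methoxy-3-oxopropyl)-5-oxo-1,3-dioxolan-4-yl]pent-4-enoic acid F4. Warm aqueous HCl in dioxane then removes the acetal and closes the lactone, arriving at 10.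

Step 3. Equilibration may give too little of the cis acetal, or closure through the side-chain carboxyl to the six-membered dioxanone may compete. The fallback replaces thermodynamic transacetalization of the free acid by kinetically controlled silyl-transfer acetalization; it sets out from 4 and comes back at 6. Persilylation of 4 with N,O-bis(trimethylsilyl)acetamide should give the tris(trimethylsilyl) derivative of 4 (silyl ether and two silyl esters) F5. With 5 and catalytic Me3SiOTf in CH2Cl2 at -78 °C, the oxocarbenium ion from the acetal is captured by the silyl ether and then by the adjacent silyl ester in the faster five-membered closure. Aqueous work-up cleaves the remaining silyl ester and delivers 6.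

Step 9. Homodimerization of 15 and sequestration of the ruthenium carbene by its α-hydroxy ester may leave the hindered allyl group of 11 unconverted. The fallback joins the fragments by C–O bond formation instead; it sets out from 11 and comes back at 16. Cross-metathesis of 11 with a large excess of the simple alkene 14 should give benzyl (2R)-2-[(2R,4E)-1-(benzyloxy)-12-bromo-1-oxododec-4-en-2-yl]-5-oxooxolane-2-carboxylate F6. Displacement of its bromide by the potassium carboxylate of 13 (KHCO3, DMF, 45 °C) gives 16.

**Further compounds**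

F1 | step 4 | diethyl (2R,3R)-2-[(4-nitrobenzoyl)oxy]-3-(prop-2-en-1-yl)butanedioate | C=CC[C@@H](C(=O)OCC)[C@@H](OC(=O)c1ccc(cc1)[N+](=O)[O-])C(=O)OCC
F2 | step 4 | (2R,3R)-2-hydroxy-3-(prop-2-en-1-yl)butanedioic acid | C=CC[C@@H](C(=O)O)[C@@H](O)C(=O)O
F3 | step 4 | (2R)-2-[(2R,4R)-2-tert-butyl-5-oxo-1,3-dioxolan-4-yl]pent-4-enoic acid | C=CC[C@@H](C(=O)O)[C@H]1O[C@@H](C(C)(C)C)OC1=O
F4 | step 4 | (2R)-2-[(2R,4R)-2-tert-butyl-4-(3-methoxy-3-oxopropyl)-5-oxo-1,3-dioxolan-4-yl]pent-4-enoic acid | C=CC[C@@H](C(=O)O)[C@@]1(CCC(=O)OC)O[C@@H](C(C)(C)C)OC1=O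
F5 | step 3 | tris(trimethylsilyl) derivative of 4 (silyl ether and two silyl esters) | C=CC[C@@H](C(=O)O[Si](C)(C)C)[C@H](O[Si](C)(C)C)C(=O)O[Si](C)(C)C
F6 | step 9 | benzyl (2R)-2-[(2R,4E)-1-(benzyloxy)-12-bromo-1-oxododec-4-en-2-yl]-5-oxooxolane-2-carboxylate | BrCCCCCCC/C=C/C[C@@H](C(=O)OCc1ccccc1)[C@@]1(C(=O)OCc2ccccc2)CCC(=O)O1
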